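**Retrosynthetic overview**
Numbering: C1 allyl bridgehead, C2 CH2, C3 CH(OMe), C4 C=O, C5 OMe bridgehead, C6 CH(aryl), C7 CH(Me), C8 CH(OH); exo is the side of C8, endo the side of C6–C7.
Feature used: the six-membered ring C1–C2–C3–C4–C5–C8 is a three-carbon bridge C2–C3–C4 laid across both α-carbons (C1, C5) of a C8 cyclopentanone (ring C1–C7–C6–C5–C8). Acrolein can therefore supply it, forming C1–C2 by conjugate addition and C4–C5 by aldol addition.
The cyclopentanone is bought as (S)-4-silyloxycyclopentenone. Aryl (C6), OMe (C5), the C1=C7 enone, allyl (C1) and methyl (C7) follow in that order, each new centre trans to its neighbour, and the last addition is trapped as the C1=C8 silyl enol ether.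
After the annulation, C8 is reduced while C4 still carries an axial silyl ether, and C4 is then oxidised. C3 passes through the diosphenol methyl ether so that its hydrogen arrives last, from the exo face; an oxygen electrophile entering from that face would give the C3 epimer.
Ring order: five-membered ring (purchased), then six-membered ring (step 10).

Key step: step 10

Conventions: Ar = 4-methoxy-3-(triisopropylsilyloxy)phenyl. On the monocyclic compounds, β is the face of the C7 substituent and α the face of the aryl group.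
Assumption: the (S)-enantiomer of 4-(tert-butyldimethylsilyloxy)cyclopent-2-enone is taken as purchasable, like its antipode.

**Step 1**
Reactants: 1 5-bromo-2-methoxyphenol
Product: 2 (5-bromo-2-methoxyphenoxy)triisopropylsilane
Conditions: iPr3SiCl, imidazole, DMF, rt
Reagents that add atoms: chlorotriisopropylsilane, CC(C)[Si](Cl)(C(C)C)C(C)C
Why: Imidazole-promoted O-silylation of a phenol; the triisopropylsilyl ether should survive the organomagnesium, amine-base, acidic-fluoride and oxidation steps ahead and still leave with buffered fluoride at the end.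

**Step 2**
Reactants: 2 (5-bromo-2-methoxyphenoxy)triisopropylsilane; 3 (S)-4-(tert-butyldimethylsilyloxy)cyclopent-2-en-1-one
Product: 5 trimethylsilyl enol ether of trans-3-Ar-4-(tert-butyldimethylsilyloxy)cyclopentanone (C5=C8 double bond; C6-Ar α; C7-OSi β), via arylmagnesium bromide 4 (not isolated)
Conditions: Mg, THF, 40 °C; then CuBr·SMe2 (15 mol %), Me3SiCl, 3, THF, −78 °C; Et3N, aq NaHCO3
Reagents that add atoms: chlorotrimethylsilane, C[Si](C)(C)Cl; magnesium, [Mg] (stays only in 4)
Why: Copper-catalysed, Me3SiCl-accelerated conjugate addition of an arylmagnesium bromide: the aryl group should enter C6 anti to the C7 silyloxy group, which sets C6, and O-silylation fixes the enolate as the C5=C8 enol ether needed for oxygenation at C5.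

**Step 3**
Reactants: 5 trimethylsilyl enol ether
Product: 7 2-hydroxy-3-Ar-4-(tert-butyldimethylsilyloxy)cyclopentanone (C5-OH β; C6-Ar α; C7-OSi β), via α-trimethylsilyloxy ketone 6 (not isolated)
Conditions: mCPBA, NaHCO3, CH2Cl2, −20 °C; then 10% aq citric acid, THF, 0 °C
Reagents that add atoms: 3-chloroperoxybenzoic acid, O=C(OO)c1cccc(Cl)c1
Why: Rubottom oxidation: the enol ether should be epoxidised anti to the neighbouring C6 aryl group, silyl migration gives 6, and dilute acid frees the C5 hydroxyl while the bulkier silyl ethers stay.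

**Step 4**
Reactants: 7 2-hydroxy ketone
Product: 8 2-methoxy-3-Ar-4-(tert-butyldimethylsilyloxy)cyclopentanone (C5-OMe β; C6-Ar α; C7-OSi β)
Conditions: Me3OBF4, 1,8-bis(dimethylamino)naphthalene, 4 Å MS, CH2Cl2, rt
Reagents that add atoms: trimethyloxonium tetrafluoroborate, C[O+](C)C.F[B-](F)(F)F
Why: O-Alkylation with an oxonium salt and a non-nucleophilic proton scavenger works without enolate formation, so β-elimination of the C7 silyloxy group and α-ketol shift should not intervene.

**Step 5**
Reactants: 8 2-methoxy ketone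
Product: 9 4-hydroxy-2-methoxy-3-Ar-cyclopentanone (C5-OMe β; C6-Ar α; C7-OH β)
Conditions: 48% aq HF, MeCN, 0 °C
Reagents that add atoms: none
Why: Acidic fluoride cleaves a secondary alkyl tert-butyldimethylsilyl ether far faster than an aryl triisopropylsilyl ether, so only C7–OH is freed.

**Step 6**
Reactants: 9 β-hydroxy ketone
Product: 11 trans-4-Ar-5-methoxycyclopent-2-en-1-one (C1=C7 enone; C5-OMe β; C6-Ar α), via C7 mesylate 10 (not isolated)
Conditions: MsCl, Et3N, CH2Cl2, −20 → 0 °C
Reagents that add atoms: methanesulfonyl chloride, CS(=O)(=O)Cl (stays only in 10)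
Why: Mesylation and E1cB elimination through the only acidic neighbour, C1–H, place the alkene at C1=C7 without any regiochemical choice, and Et3N is weak enough to leave the doubly activated C6–H of 11 alone, so that C6 is not scrambled and the alkene does not drift into conjugation with the arene.

**Step 7**
Reactants: 11 enone
Product: 12 2-iodo-4-Ar-5-methoxycyclopent-2-en-1-one
Conditions: I2, pyridine, CH2Cl2, 0 °C → rt
Reagents that add atoms: iodine, II
Why: α-Iodination of an enone by reversible addition of pyridine to C7, iodination of the enolate at C1 and loss of pyridine (Baylis–Hillman-type sequence), again under weakly basic conditions.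

**Step 8**
Reactants: 12 α-iodoenone; 13 allyltributylstannane
Product: 14 2-allyl-4-Ar-5-methoxycyclopent-2-en-1-one (C5-OMe β; C6-Ar α)
Conditions: Pd2(dba)3 (2.5 mol %), AsPh3, CuI, NMP, rt
Reagents that add atoms: allyltributylstannane 13, C=CC[Sn](CCCC)(CCCC)CCCC
Why: Stille coupling of an α-iodoenone under neutral conditions (AsPh3 and CuI speed up transmetallation) should put the allyl group on C1 and nowhere else.

**Step 9**
Reactants: 14 2-allyl enone
Product: 15 2-allyl-5-methoxy-3-methyl-4-Ar-cyclopent-1-enyl trimethylsilyl ether (C1=C8 double bond; C5-OMe β; C6-Ar α; C7-Me β)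
Conditions: Me2CuLi (MeLi, CuI), Me3SiCl, Et2O–THF, −78 °C; Et3N, aq NaHCO3
Reagents that add atoms: lithium dimethylcuprate, [Li+].C[Cu-]C; chlorotrimethylsilane, C[Si](C)(C)Cl
Why: Me3SiCl-accelerated 1,4-addition of Me2CuLi: methyl should add to C7 anti to the adjacent C6 aryl group, which sets C7, and in situ O-silylation gives the C1=C8 enol ether as a single regioisomer that deprotonation of the ketone could not provide.

**Step 10**
Reactants: 15 silyl enol ether; 16 acrolein
Product: 18 1-allyl-4-hydroxy-5-methoxy-7-methyl-6-Ar-bicyclo[3.2.1]octan-8-one (6-endo-Ar; 7-exo-Me; 4-OH axial on the exo face), via keto aldehyde 17 (not isolated)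
Conditions: 16, Bn2NH·CF3CO2H (20 mol %), H2O, CH2Cl2, −20 → 0 °C; volatiles off; DBU, CH2Cl2, 0 °C → rt
Reagents that add atoms: acrolein 16, C=CC=O
Why: Dibenzylammonium trifluoroacetate turns acrolein into its iminium ion, C1 of 15 adds to the terminal carbon (C1–C2), water takes up the silyl group and hydrolyses the enamine to keto aldehyde 17, and DBU then enolises the C8 ketone toward C5, which adds to the aldehyde carbon (C4–C5). The first stage is an iminium-catalysed Mukaiyama–Michael addition to acrolein, and the whole is the classical α,α′-annulation of a cyclopentanone with an enal to a bicyclo[3.2.1]octan-8-one, amidine bases being known to close such bridged ketols from plain ketone α-positions. Ring C1–C2–C3–C4–C5–C8 closes in a 6-(enolendo)-exo-trig aldol addition. C1 is set by approach of the electrophile anti to the adjacent C7 methyl group (allyl ends cis to methyl), C5 by the three-atom tether, which can reach only the face on which it hangs, and C4 by the aldehyde oxygen turning away from the C6 aryl group, which leaves the hydroxyl axial on the side of C8. 1,4- over 1,2-addition is secured by the iminium activation (oxophilic Lewis acids tend to give the aldol adduct with enals) and by the fully substituted C1, C1 versus C5 by the regiodefined enol ether, and in 17 the quaternary C1 leaves C5 as the only ketone α-position while the aldehyde enolate could only close a four-membered ring. The ketol cannot dehydrate toward the quaternary C5, and excess acrolein is stripped before DBU is added so that it cannot oligomerise.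

**Step 11**
Reactants: 18 ketol
Product: 19 1-allyl-5-methoxy-7-methyl-6-Ar-4-(triethylsilyloxy)bicyclo[3.2.1]octan-8-one
Conditions: Et3SiOTf, 2,6-lutidine, CH2Cl2, −78 → 0 °C
Reagents that add atoms: triethylsilyl trifluoromethanesulfonate, CC[Si](CC)(CC)OS(=O)(=O)C(F)(F)F
Why: Silylation with a silyl triflate and a hindered pyridine (18 has no α-hydrogen at C8, so no enol silane can form) blocks retro-aldol cleavage, prevents alkoxide-directed hydride delivery to the wrong face and adds bulk on the C2–C4 side of C8.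

**Step 12**
Reactants: 19 silyl ether ketone
Product: 21 1-allyl-5-methoxy-7-methyl-6-Ar-bicyclo[3.2.1]octane-4,8-diol (4-OH axial, exo; 8-OH over the C2–C4 bridge), via C4 triethylsilyl ether alcohol 20 (not isolated)
Conditions: NaBH4, MeOH–THF, −20 °C; then 1 M aq HCl to pH 2, 0 °C → rt
Reagents that add atoms: none
Why: Borohydride reduction under steric approach control: the strained C8 ketone is screened on the C2–C4 side by the axial C4 silyl ether and the axial C2–H, so hydride should arrive from the C6–C7 side and leave the hydroxyl over the three-carbon bridge, which sets C8, and the acidic quench then hydrolyses the triethylsilyl ether.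

**Step 13**
Reactants: 21 diol
Product: 22 1-allyl-8-hydroxy-5-methoxy-7-methyl-6-Ar-bicyclo[3.2.1]octan-4-one
Conditions: Dess–Martin periodinane (1.05 equiv), NaHCO3, CH2Cl2, 0 °C
Reagents that add atoms: none
Why: Chemoselective Dess–Martin oxidation: C4–OH has only one quaternary neighbour and sheds a 1,3-diaxial O/O contact on oxidation, whereas C8–OH lies between two quaternary carbons and would have to go back to a strained bridge ketone.

**Step 14**
Reactants: 22 hydroxy ketone
Product: 23 1-allyl-5-methoxy-7-methyl-6-Ar-4,8-bis(trimethylsilyloxy)bicyclo[3.2.1]oct-3-ene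
Conditions: Me3SiOTf, Et3N, CH2Cl2, 0 °C
Reagents that add atoms: trimethylsilyl trifluoromethanesulfonate, C[Si](C)(C)OS(=O)(=O)C(F)(F)F
Why: Soft enolisation with silyl triflate and amine: C5 is quaternary, so the C4 ketone can enolise only toward C3, and the C8 hydroxyl is capped in the same operation, so that no free alkoxide able to start retro-aldol cleavage of C5–C8 is ever present.

**Step 15**
Reactants: 23 bis-silyl enol ether
Product: 25 1-allyl-3,8-dihydroxy-5-methoxy-7-methyl-6-Ar-bicyclo[3.2.1]octan-4-one (3-OH drawn exo), via bis(trimethylsilyl) ketol 24 (not isolated)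
Conditions: mCPBA (1.05 equiv), NaHCO3, CH2Cl2, −20 °C; then 10% aq citric acid, THF, rt
Reagents that add atoms: 3-chloroperoxybenzoic acid, O=C(OO)c1cccc(Cl)c1
Why: Rubottom oxidation, in which the enol ether reacts far faster than the monosubstituted allyl alkene; the configuration created at C3 (drawn exo) is of no consequence because step 16 erases it.

**Step 16**
Reactants: 25 α-ketol
Product: 26 1-allyl-3,8-dihydroxy-5-methoxy-7-methyl-6-Ar-bicyclo[3.2.1]oct-2-en-4-one (diosphenol)
Conditions: Cu(OAc)2·H2O (2.2 equiv), MeOH, 40 °C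
Reagents that add atoms: none
Why: Cu(OAc)2 oxidises α-ketols to 1,2-diketones and leaves isolated alcohols such as C8–OH alone; the 3,4-dione can enolise only toward C2 and should rest as the diosphenol.

**Step 17**
Reactants: 26 diosphenol
Product: 27 1-allyl-8-hydroxy-3,5-dimethoxy-7-methyl-6-Ar-bicyclo[3.2.1]oct-2-en-4-one
Conditions: Me3SiCHN2, MeOH–toluene, 0 °C → rt
Reagents that add atoms: (trimethylsilyl)diazomethane, C[Si](C)(C)C=[N+]=[N-]
Why: Methylation of the acidic enol with (trimethylsilyl)diazomethane in methanol takes place under neutral conditions, at which the C8 alcohol is not acidic enough to react and retro-aldol cleavage has no base to start it.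

**Step 18**
Reactants: 27 methoxy enone
Product: 28 O-triisopropylsilyl ether of the target (3-endo-OMe; 6-endo-Ar; 7-exo-Me; 8-OH over the C2–C4 bridge)
Conditions: [(Ph3P)CuH]6, H2O, degassed toluene, rt; pH 7 buffer
Reagents that add atoms: none
Why: Copper hydride conjugate reduction, selective for the enone over the isolated allyl alkene: hydride goes to C2 and the C3=C4 enolate should be protonated at C3 from the exo face, where the C8 hydroxyl hangs about 3 Å above C3 and can relay the proton through a six-membered transition state while the endo face is walled off by the C6 aryl ring, so that hydrogen ends exo and methoxy endo, which sets C3.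

**Step 19**
Reactants: 28 silyl ether of the target
Product: 29 CNP0209708.1, (1S,3S,5S,6S,7R,8S)-1-allyl-8-hydroxy-6-(3-hydroxy-4-methoxyphenyl)-3,5-dimethoxy-7-methylbicyclo[3.2.1]octan-4-one (numbering used here)
Conditions: Bu4NF, AcOH (1:1), THF, 0 °C
Reagents that add atoms: none
Why: Fluoride cleavage of the aryl silyl ether, buffered with acetic acid so that neither the epimerisable C3 nor the retro-aldol-prone C8–C5–C4 hydroxy ketone sees base.

**Compound list**
1 | 5-bromo-2-methoxyphenol | COc1ccc(Br)cc1O | starting material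
2 | (5-bromo-2-methoxyphenoxy)triisopropylsilane | COc1ccc(Br)cc1O[Si](C(C)C)(C(C)C)C(C)C | intermediate
3 | (S)-4-(tert-butyldimethylsilyloxy)cyclopent-2-en-1-one | O=C1C=C[C@@H](O[Si](C)(C)C(C)(C)C)C1 | starting material
4 | [4-methoxy-3-(triisopropylsilyloxy)phenyl]magnesium bromide | COc1ccc([Mg]Br)cc1O[Si](C(C)C)(C(C)C)C(C)C | intermediate
5 | trimethylsilyl enol ether of trans-3-Ar-4-(tert-butyldimethylsilyloxy)cyclopentanone | C[Si](C)(C)OC1=C[C@H](c2ccc(OC)c(O[Si](C(C)C)(C(C)C)C(C)C)c2)[C@@H](O[Si](C)(C)C(C)(C)C)C1 | intermediate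
6 | 2-(trimethylsilyloxy)-3-Ar-4-(tert-butyldimethylsilyloxy)cyclopentanone | O=C1[C@@H](O[Si](C)(C)C)[C@H](c2ccc(OC)c(O[Si](C(C)C)(C(C)C)C(C)C)c2)[C@@H](O[Si](C)(C)C(C)(C)C)C1 | intermediate
7 | 2-hydroxy-3-Ar-4-(tert-butyldimethylsilyloxy)cyclopentanone | O=C1[C@@H](O)[C@H](c2ccc(OC)c(O[Si](C(C)C)(C(C)C)C(C)C)c2)[C@@H](O[Si](C)(C)C(C)(C)C)C1 | intermediate
8 | 2-methoxy-3-Ar-4-(tert-butyldimethylsilyloxy)cyclopentanone | O=C1[C@@H](OC)[C@H](c2ccc(OC)c(O[Si](C(C)C)(C(C)C)C(C)C)c2)[C@@H](O[Si](C)(C)C(C)(C)C)C1 | intermediate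
9 | 4-hydroxy-2-methoxy-3-Ar-cyclopentanone | O=C1[C@@H](OC)[C@H](c2ccc(OC)c(O[Si](C(C)C)(C(C)C)C(C)C)c2)[C@@H](O)C1 | intermediate
10 | 4-(methylsulfonyloxy)-2-methoxy-3-Ar-cyclopentanone | O=C1[C@@H](OC)[C@H](c2ccc(OC)c(O[Si](C(C)C)(C(C)C)C(C)C)c2)[C@@H](OS(C)(=O)=O)C1 | intermediate
11 | trans-4-Ar-5-methoxycyclopent-2-en-1-one | O=C1[C@@H](OC)[C@H](c2ccc(OC)c(O[Si](C(C)C)(C(C)C)C(C)C)c2)C=C1 | intermediate
12 | 2-iodo-4-Ar-5-methoxycyclopent-2-en-1-one | O=C1[C@@H](OC)[C@H](c2ccc(OC)c(O[Si](C(C)C)(C(C)C)C(C)C)c2)C=C1I | intermediate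
13 | allyltributylstannane | C=CC[Sn](CCCC)(CCCC)CCCC | starting material
14 | 2-allyl-4-Ar-5-methoxycyclopent-2-en-1-one | O=C1[C@@H](OC)[C@H](c2ccc(OC)c(O[Si](C(C)C)(C(C)C)C(C)C)c2)C=C1CC=C | intermediate
15 | 2-allyl-5-methoxy-3-methyl-4-Ar-cyclopent-1-enyl trimethylsilyl ether | C=CCC1=C(O[Si](C)(C)C)[C@@H](OC)[C@H](c2ccc(OC)c(O[Si](C(C)C)(C(C)C)C(C)C)c2)[C@H]1C | intermediate
16 | acrolein | C=CC=O | starting material
17 | 3-(1-allyl-4-methoxy-2-methyl-3-Ar-5-oxocyclopentyl)propanal | C=CC[C@]1(CCC=O)[C@H](C)[C@@H](c2ccc(OC)c(O[Si](C(C)C)(C(C)C)C(C)C)c2)[C@H](OC)C1=O | intermediate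
18 | 1-allyl-4-hydroxy-5-methoxy-7-methyl-6-Ar-bicyclo[3.2.1]octan-8-one | C=CC[C@]12CC[C@@H](O)[C@](OC)([C@H](c3ccc(OC)c(O[Si](C(C)C)(C(C)C)C(C)C)c3)[C@H]1C)C2=O | intermediate
19 | 4-O-triethylsilyl ether of 18 | C=CC[C@]12CC[C@@H](O[Si](CC)(CC)CC)[C@](OC)([C@H](c3ccc(OC)c(O[Si](C(C)C)(C(C)C)C(C)C)c3)[C@H]1C)C2=O | intermediate
20 | 1-allyl-5-methoxy-7-methyl-6-Ar-4-(triethylsilyloxy)bicyclo[3.2.1]octan-8-ol | C=CC[C@]12CC[C@@H](O[Si](CC)(CC)CC)[C@](OC)([C@H](c3ccc(OC)c(O[Si](C(C)C)(C(C)C)C(C)C)c3)[C@H]1C)[C@H]2O | intermediate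
21 | 1-allyl-5-methoxy-7-methyl-6-Ar-bicyclo[3.2.1]octane-4,8-diol | C=CC[C@]12CC[C@@H](O)[C@](OC)([C@H](c3ccc(OC)c(O[Si](C(C)C)(C(C)C)C(C)C)c3)[C@H]1C)[C@H]2O | intermediate
22 | 1-allyl-8-hydroxy-5-methoxy-7-methyl-6-Ar-bicyclo[3.2.1]octan-4-one | C=CC[C@]12CCC(=O)[C@](OC)([C@H](c3ccc(OC)c(O[Si](C(C)C)(C(C)C)C(C)C)c3)[C@H]1C)[C@H]2O | intermediate
23 | 1-allyl-5-methoxy-7-methyl-6-Ar-4,8-bis(trimethylsilyloxy)bicyclo[3.2.1]oct-3-ene | C=CC[C@]12CC=C(O[Si](C)(C)C)[C@](OC)([C@H](c3ccc(OC)c(O[Si](C(C)C)(C(C)C)C(C)C)c3)[C@H]1C)[C@H]2O[Si](C)(C)C | intermediate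
24 | 1-allyl-5-methoxy-7-methyl-6-Ar-3,8-bis(trimethylsilyloxy)bicyclo[3.2.1]octan-4-one | C=CC[C@]12C[C@@H](O[Si](C)(C)C)C(=O)[C@](OC)([C@H](c3ccc(OC)c(O[Si](C(C)C)(C(C)C)C(C)C)c3)[C@H]1C)[C@H]2O[Si](C)(C)C | intermediate
25 | 1-allyl-3,8-dihydroxy-5-methoxy-7-methyl-6-Ar-bicyclo[3.2.1]octan-4-one | C=CC[C@]12C[C@@H](O)C(=O)[C@](OC)([C@H](c3ccc(OC)c(O[Si](C(C)C)(C(C)C)C(C)C)c3)[C@H]1C)[C@H]2O | intermediate
26 | 1-allyl-3,8-dihydroxy-5-methoxy-7-methyl-6-Ar-bicyclo[3.2.1]oct-2-en-4-one | C=CC[C@]12C=C(O)C(=O)[C@](OC)([C@H](c3ccc(OC)c(O[Si](C(C)C)(C(C)C)C(C)C)c3)[C@H]1C)[C@H]2O | intermediate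
27 | 1-allyl-8-hydroxy-3,5-dimethoxy-7-methyl-6-Ar-bicyclo[3.2.1]oct-2-en-4-one | C=CC[C@]12C=C(OC)C(=O)[C@](OC)([C@H](c3ccc(OC)c(O[Si](C(C)C)(C(C)C)C(C)C)c3)[C@H]1C)[C@H]2O | intermediate
28 | O-triisopropylsilyl ether of the target | C=CC[C@]12C[C@H](OC)C(=O)[C@](OC)([C@H](c3ccc(OC)c(O[Si](C(C)C)(C(C)C)C(C)C)c3)[C@H]1C)[C@H]2O | intermediate
29 | CNP0209708.1 | C=CC[C@]12C[C@H](OC)C(=O)[C@](OC)([C@H](c3ccc(OC)c(O)c3)[C@H]1C)[C@H]2O | target

Total step count: 19
Longest linear sequence: 19 steps (from 1; 18 from 3)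

**Steps most likely to fail**

*Step 10.* Four things may go wrong.
- The silyl group of 15 may be lost by protonation before C1–C2 forms.
- The iminium ion may approach syn to the C7 methyl group.
- Acrolein may be released from the congested C1 by retro-Michael reaction once DBU is present.
- The aldol equilibrium may stay open, because C4–C5 is made cis to the C6 aryl group.

Fallback (alkylation instead of conjugate addition), from 15 back to 17: 15 is cleaved with MeLi (THF, 0 °C) to the regiodefined lithium enolate F1. This is alkylated at C1, again anti to the methyl group, with 2-(2-iodoethyl)-1,3-dioxolane (DMPU, −40 °C → rt) to give the keto acetal F2. PPTS in wet acetone then frees keto aldehyde 17, which DBU closes to 18.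

*Step 12.* Facial selectivity may be poor, because the C6–C7 side from which hydride must come carries the exo methyl group, so part of the hydride may arrive from the C2–C4 side.

Fallback (electron transfer under chelate control instead of hydride attack), from 18 back to 21: the unprotected ketol 18 is reduced with SmI2/H2O/Et3N in THF. Samarium bound to the C4 oxygen should hold the ketyl oxygen on the C2–C4 side, so that C8 is protonated from the C6–C7 side. The bridgehead C5–OMe bond lies in the carbonyl plane and cannot be expelled. Diol 21 results directly, and this fallback makes no compound outside the list (F0).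

*Step 18.* Four things may go wrong.
- Hydride transfer to the neopentyl C2 of the electron-rich methoxy enone may be slow.
- 1,2-Reduction may compete.
- The enolate may be protonated from the endo face.
- C3 may drift to the more stable exo-methoxy epimer if the medium turns basic.

Fallback (carbenoid O–H insertion instead of conjugate reduction), from 22 back to 28:
1. 22 is silylated (Et3SiOTf, 2,6-lutidine) to the C8 triethylsilyl ether ketone F3.
2. LiHMDS and CF3CO2CH2CF3 give the α-trifluoroacetyl ketone F4.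
3. F4 is taken on without isolation with MsN3, Et3N and H2O in MeCN (Regitz-type detrifluoroacetylative diazo transfer) to the α-diazo ketone F5.
4. Rh2(OAc)4 in MeOH–CH2Cl2 at 0 °C inserts methanol, and the methoxy enol so released is protonated last at C3, giving the C8 triethylsilyl ether of the methoxy ketone F6.
5. PPTS in MeOH removes the triethylsilyl group to give 28.

**Further compounds**
F1 | step 10 | lithium enolate of 2-allyl-5-methoxy-3-methyl-4-Ar-cyclopentanone (C1=C8) | [Li+].C=CCC1=C([O-])[C@@H](OC)[C@H](c2ccc(OC)c(O[Si](C(C)C)(C(C)C)C(C)C)c2)[C@H]1C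
F2 | step 10 | 2-allyl-2-[2-(1,3-dioxolan-2-yl)ethyl]-5-methoxy-3-methyl-4-Ar-cyclopentanone | C=CC[C@]1(CCC2OCCO2)[C@H](C)[C@@H](c2ccc(OC)c(O[Si](C(C)C)(C(C)C)C(C)C)c2)[C@H](OC)C1=O
F0 | step 12 | none | none
F3 | step 18 | 1-allyl-5-methoxy-7-methyl-6-Ar-8-(triethylsilyloxy)bicyclo[3.2.1]octan-4-one | C=CC[C@]12CCC(=O)[C@](OC)([C@H](c3ccc(OC)c(O[Si](C(C)C)(C(C)C)C(C)C)c3)[C@H]1C)[C@H]2O[Si](CC)(CC)CC
F4 | step 18 | 3-(trifluoroacetyl) derivative of F3 (C3 configurationally labile) | C=CC[C@]12CC(C(=O)C(F)(F)F)C(=O)[C@](OC)([C@H](c3ccc(OC)c(O[Si](C(C)C)(C(C)C)C(C)C)c3)[C@H]1C)[C@H]2O[Si](CC)(CC)CC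
F5 | step 18 | 3-diazo derivative of F3 | C=CC[C@]12CC(=[N+]=[N-])C(=O)[C@](OC)([C@H](c3ccc(OC)c(O[Si](C(C)C)(C(C)C)C(C)C)c3)[C@H]1C)[C@H]2O[Si](CC)(CC)CC
F6 | step 18 | 8-O-triethylsilyl ether of 28 | C=CC[C@]12C[C@H](OC)C(=O)[C@](OC)([C@H](c3ccc(OC)c(O[Si](C(C)C)(C(C)C)C(C)C)c3)[C@H]1C)[C@H]2O[Si](CC)(CC)CC
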